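**Retrosynthetic overview**
- Ubiquinol-6 is achiral; the only stereochemical issue is the five E trisubstituted alkenes. No ring is formed: the aromatic ring is bought as coenzyme Q0.
- Disconnection 1: aryl C6–C1′ bond, made by Lewis-acid coupling of CoQ0 with all-E hexaprenyl stannane, which gives the hydroquinone directly.
- Disconnection 2: C12′–C13′ bond of the C30 chain, made head-to-tail by alkylating farnesyl phenyl sulfone with 12-bromofarnesyl acetate (C15 + C15), then Pd/hydride desulfonylation.
- All E geometries come from (E,E)-farnesol and (E,E)-farnesyl bromide, plus one E-selective SeO2 allylic oxidation.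

Assumptions: "single enantiomer" is read as the single all-E isomer, since there are no stereocentres. Buying CoQ6 and reducing it is not counted as a synthesis. The route is designed from literature precedent and has not been run.

**Step 1**
Reactants: 1, (2E,6E)-farnesol
Product: 2, (2E,6E)-farnesyl acetate
Conditions: Ac2O, pyridine, DMAP (cat.), CH2Cl2, 0 °C → rt
Reagents that add atoms: acetic anhydride, CC(=O)OC(C)=O
Why: DMAP-catalysed O-acylation protects the primary alcohol and deactivates the 2,3-alkene toward the next oxidation.

**Step 2**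
Reactants: 2
Product: 3, (2E,6E,10E)-12-hydroxy-3,7,11-trimethyldodeca-2,6,10-trien-1-yl acetate
Conditions: SeO2 (cat.), t-BuOOH, salicylic acid (cat.), CH2Cl2, 0 °C → rt; then NaBH4, EtOH, 0 °C (returns over-oxidised enal to the alcohol)
Reagents that add atoms: selenium dioxide, O=[Se]=O; tert-butyl hydroperoxide, CC(C)(C)OO (terminal oxidant)
Why: Sharpless SeO2/TBHP allylic oxidation (ene then [2,3]-sigmatropic shift) hydroxylates the E-methyl of the terminal, most electron-rich alkene, giving the E allylic alcohol.

**Step 3**
Reactants: 3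
Product: 4, (2E,6E,10E)-12-bromo-3,7,11-trimethyldodeca-2,6,10-trien-1-yl acetate
Conditions: CBr4, PPh3, CH2Cl2, −20 → 0 °C; use immediately
Reagents that add atoms: carbon tetrabromide, BrC(Br)(Br)Br
Why: Appel bromination of a primary allylic alcohol is neutral and SN2, so the acetate and the 10E geometry are untouched.

**Step 4**
Reactants: 5, (2E,6E)-farnesyl bromide; 6, sodium benzenesulfinate
Product: 7, (2E,6E)-farnesyl phenyl sulfone
Conditions: DMF, rt
Reagents that add atoms: sodium benzenesulfinate (6), [Na+].[O-]S(=O)c1ccccc1
Why: SN2 S-alkylation of the sulfinate at the primary allylic bromide gives the allyl sulfone with the alkene geometry retained.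

**Step 5**
Reactants: 7 (1.1 equiv); 4
Product: 8, (2E,6E,10E,14E,18E)-3,7,11,15,19,23-hexamethyl-13-(phenylsulfonyl)tetracosa-2,6,10,14,18,22-hexaen-1-yl acetate, racemic at C13
Conditions: n-BuLi, THF/DMPU, −78 °C; then 4, −78 °C
Reagents that add atoms: none
Why: Biellmann/Grieco–Masaki-type α-alkylation of the lithiated allyl sulfone by the allylic bromide forms the C12–C13 bond with no alkene touched; the acetate survives at −78 °C, and the transient C13 stereocentre is erased in step 6.

**Step 6**
Reactants: 8
Product: 9, all-E hexaprenol, (2E,6E,10E,14E,18E)-3,7,11,15,19,23-hexamethyltetracosa-2,6,10,14,18,22-hexaen-1-ol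
Conditions: LiBHEt3 (6 equiv), THF, −78 → 0 °C; then PdCl2(dppp) (5 mol %), 0 °C → rt
Reagents that add atoms: none
Why: Super-Hydride first cleaves the acetate, so Pd cannot ionise the allylic C1–O; Pd(0)/dppp then performs reductive desulfonylation via a π-allyl complex, delivering hydride to the less substituted C13 and keeping the 14E trisubstituted alkene in place.

**Step 7**
Reactants: 9
Product: 10, all-E hexaprenyl trimethylstannane, trimethyl[(2E,6E,10E,14E,18E)-3,7,11,15,19,23-hexamethyltetracosa-2,6,10,14,18,22-hexaen-1-yl]stannane
Conditions: n-BuLi, THF, −78 °C; MsCl; then Me3SnLi (from Me3SnCl/Li), −78 → 0 °C; filter through basic alumina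
Reagents that add atoms: trimethylstannyl lithium, [Li][Sn](C)(C)C
Why: One-pot mesylation of the lithium alkoxide followed by SN2 displacement with the stannyl anion at the primary allylic carbon retains the 2E geometry; volatile tin by-products are removed under vacuum.

**Step 8**
Reactants: 10; 11, coenzyme Q0 (2,3-dimethoxy-5-methyl-1,4-benzoquinone, 1.5 equiv)
Product: 12, ubiquinol-6 (target)
Conditions: BF3·OEt2 (3 equiv), CH2Cl2, −78 → −30 °C, Ar; then degassed aq. Na2S2O4 work-up; chromatography with degassed solvents under Ar, store at −20 °C under Ar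
Reagents that add atoms: none
Why: Naruta-type BF3-mediated allylstannane–quinone coupling places the linear prenyl chain on the only free ring carbon (C6) with the 2′E geometry carried through and gives the hydroquinone; the dithionite wash returns any air- or CoQ0-oxidised product to the quinol.

**Compound list**
1 | (2E,6E)-farnesol | OC/C=C(\C)CC/C=C(\C)CCC=C(C)C | starting material
2 | (2E,6E)-farnesyl acetate | CC(=O)OC/C=C(\C)CC/C=C(\C)CCC=C(C)C | intermediate
3 | (2E,6E,10E)-12-hydroxyfarnesyl acetate | CC(=O)OC/C=C(\C)CC/C=C(\C)CC/C=C(\C)CO | intermediate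
4 | (2E,6E,10E)-12-bromofarnesyl acetate | CC(=O)OC/C=C(\C)CC/C=C(\C)CC/C=C(\C)CBr | intermediate
5 | (2E,6E)-farnesyl bromide | BrC/C=C(\C)CC/C=C(\C)CCC=C(C)C | starting material
6 | sodium benzenesulfinate | [Na+].[O-]S(=O)c1ccccc1 | starting material
7 | (2E,6E)-farnesyl phenyl sulfone | O=S(=O)(C/C=C(\C)CC/C=C(\C)CCC=C(C)C)c1ccccc1 | intermediate
8 | C30 13-phenylsulfonyl hexaprenyl acetate (racemic at C13) | CC(=O)OC/C=C(\C)CC/C=C(\C)CC/C=C(\C)CC(/C=C(\C)CC/C=C(\C)CCC=C(C)C)S(=O)(=O)c1ccccc1 | intermediate
9 | all-E hexaprenol | OC/C=C(\C)CC/C=C(\C)CC/C=C(\C)CC/C=C(\C)CC/C=C(\C)CCC=C(C)C | intermediate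
10 | all-E hexaprenyl trimethylstannane | C[Sn](C)(C)C/C=C(\C)CC/C=C(\C)CC/C=C(\C)CC/C=C(\C)CC/C=C(\C)CCC=C(C)C | intermediate
11 | coenzyme Q0 | COC1=C(OC)C(=O)C(C)=CC1=O | starting material
12 | ubiquinol-6 | COc1c(O)c(C)c(C/C=C(\C)CC/C=C(\C)CC/C=C(\C)CC/C=C(\C)CC/C=C(\C)CCC=C(C)C)c(O)c1OC | target

**Totals**
Total steps: 8. Longest linear sequence: 7 (steps 1, 2, 3, 5, 6, 7, 8); step 4 is the one-step side branch.

**Three steps most likely to fail, with fallbacks**
1. Step 8 (stannane–quinone coupling). Risks are partial loss of 2′E geometry, BF3-induced chromanol cyclisation and a quinol/quinone mixture. Fallback: convert 9 to hexaprenyl bromide and alkylate the aryl cuprate from 1-bromo-2,3,4,5-tetramethoxy-6-methylbenzene (SN2, geometry-retentive), then CAN oxidation to CoQ6 and Na2S2O4 reduction.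
2. Step 6 (Pd/hydride desulfonylation). Risks are alkene transposition or E/Z scrambling at C14 and hydrogenolysis of the allylic C1–O. Fallback: avoid the sulfone altogether by α,α′-selective coupling of farnesylbarium (farnesyl chloride, Rieke Ba) with THP-protected 12-bromofarnesol, then THP removal to 9.
3. Step 2 (SeO2 oxidation of farnesyl acetate). Risks are C8 versus C12 selectivity, over-oxidation and modest yield. Fallback: change the chain disconnection to C10 + C20, using 8-bromogeranyl acetate (from geranyl acetate, which has only one remote alkene and oxidises cleanly) and geranylgeranyl phenyl sulfone (from all-E geranylgeraniol), converging on 9.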